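**Retrosynthetic overview**

- Target 24 comes from its tribenzyl ether 23 by hydrogenolysis; 23 comes from lactone 18 by excision of a one-carbon side chain at C5; 18 comes from dithiane adduct 17 by desulfurisation.
- Key disconnection: the C4–C(ring A benzylic) and C3–C(ring B benzylic) bonds of 17, both made in one flask from dithiane 8, (R)-butenolide 6 and benzylic bromide 14.
- Feature used: in the lactone ring (O1, C2 carbonyl, C3, C4, C5), C4 and C3 are the beta and alpha carbons of a butenolide and each needs one arylmethyl group, trans to the other. C5 is a plain CH2 in the target, so it can carry a CH2OSi group as a temporary stereocentre that steers both bond formations and is then cut off.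
- Rings: the gamma-lactone is carried from chiral-pool lactone 1 and no ring is made in the key step; it is opened and closed again once in step 12. The dithiane ring is temporary, and both arenes are bought.

Key step: step 9

Assumption: (R)-5-(hydroxymethyl)dihydrofuran-2(3H)-one (the lactone derived from D-glutamic acid) and 4-(benzyloxy)-3-methoxybenzaldehyde (O-benzylvanillin) are bought as such.

**Route**

Step 1
Reactants: 1 (R)-5-(hydroxymethyl)dihydrofuran-2(3H)-one
Product: 2 (R)-5-((tert-butyldiphenylsilyloxy)methyl)dihydrofuran-2(3H)-one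
Conditions: TBDPSCl, imidazole, DMF, 0 °C to rt
Reagents that add atoms: tert-butyl(chloro)diphenylsilane, CC(C)(C)[Si](Cl)(c1ccccc1)c1ccccc1
Why: Imidazole-promoted silylation of the only hydroxyl group (silyl ether formation) installs a bulky group that later shields one face of the ring, and the C5 stereocentre is not touched.

Step 2
Reactants: 2 (R)-5-((tert-butyldiphenylsilyloxy)methyl)dihydrofuran-2(3H)-one
Product: 4 (5R)-5-((tert-butyldiphenylsilyloxy)methyl)-3-(phenylselanyl)dihydrofuran-2(3H)-one (both C3 epimers), via lithium enolate 3 (not isolated)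
Conditions: LiN(i-Pr)2, THF, −78 °C; PhSeBr, −78 °C; aq NH4Cl
Reagents that add atoms: phenylselenyl bromide, Br[Se]c1ccccc1
Why: Deprotonation at C3, the only position alpha to the lactone carbonyl, gives the lithium enolate, which PhSeBr selenenylates (alpha-selenenylation of a lactone enolate); the C3 configuration does not matter because C3 becomes sp2 in step 3, and C5 is untouched.

Step 3
Reactants: 4 (5R)-5-((tert-butyldiphenylsilyloxy)methyl)-3-(phenylselanyl)dihydrofuran-2(3H)-one
Product: 6 (R)-5-((tert-butyldiphenylsilyloxy)methyl)furan-2(5H)-one, via selenoxide 5 (not isolated)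
Conditions: 30% H2O2, pyridine (cat.), CH2Cl2, 0 °C to rt
Reagents that add atoms: none
Why: Oxidation at selenium is followed by syn elimination of the selenoxide (selenoxide elimination) toward C4, the only carbon with a beta hydrogen, which gives the butenolide without base and so without loss of the C5 configuration.

Step 4
Reactants: 7 4-(benzyloxy)-3-methoxybenzaldehyde
Product: 8 2-(4-(benzyloxy)-3-methoxyphenyl)-1,3-dithiane
Conditions: propane-1,3-dithiol, BF3·OEt2 (cat.), CH2Cl2, 0 °C to rt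
Reagents that add atoms: propane-1,3-dithiol, SCCCS
Why: Lewis acid-catalysed dithioacetalisation of an aromatic aldehyde turns the carbonyl carbon into an acyl anion equivalent that ends as the ring A benzylic CH2.

Step 5
Reactants: 9 2-methoxyresorcinol (2-methoxybenzene-1,3-diol)
Product: 10 1,3-bis(benzyloxy)-2-methoxybenzene
Conditions: BnBr, K2CO3, DMF, 60 °C
Reagents that add atoms: benzyl bromide, BrCc1ccccc1
Why: Double Williamson ether synthesis of the two equivalent phenols with a reactive benzylic halide.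

Step 6
Reactants: 10 1,3-bis(benzyloxy)-2-methoxybenzene
Product: 12 2,4-bis(benzyloxy)-3-methoxybenzaldehyde, via aryl iminium chloride 11 (not isolated)
Conditions: POCl3, DMF, 0 to 70 °C; aq NaOAc
Reagents that add atoms: N,N-dimethylformamide, CN(C)C=O; water, O
Why: Vilsmeier–Haack formylation takes place at C4, which is ortho to one benzyloxy group and para to the other, whereas C5 is meta to both and only para to the flanked, twisted methoxy group, as in the formylation of 1,2,3-trimethoxybenzene.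

Step 7
Reactants: 12 2,4-bis(benzyloxy)-3-methoxybenzaldehyde
Product: 13 (2,4-bis(benzyloxy)-3-methoxyphenyl)methanol
Conditions: NaBH4, MeOH/THF, 0 °C
Reagents that add atoms: none
Why: Hydride reduction of an aromatic aldehyde to the benzylic alcohol.

Step 8
Reactants: 13 (2,4-bis(benzyloxy)-3-methoxyphenyl)methanol
Product: 14 2,4-bis(benzyloxy)-3-methoxybenzyl bromide
Conditions: PBr3, Et2O, 0 °C; cold aq NaHCO3 wash, used at once as a solution
Reagents that add atoms: phosphorus tribromide, BrP(Br)Br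
Why: A benzylic alcohol is converted into the bromide through its phosphite ester (PBr3 bromination), and the electron-rich bromide is kept cold and used directly in step 9.

Step 9
Reactants: 8 2-(4-(benzyloxy)-3-methoxyphenyl)-1,3-dithiane; 6 (R)-5-((tert-butyldiphenylsilyloxy)methyl)furan-2(5H)-one; 14 2,4-bis(benzyloxy)-3-methoxybenzyl bromide
Product: 17 (3R,4R,5R)-3-(2,4-bis(benzyloxy)-3-methoxybenzyl)-4-(2-(4-(benzyloxy)-3-methoxyphenyl)-1,3-dithian-2-yl)-5-((tert-butyldiphenylsilyloxy)methyl)dihydrofuran-2(3H)-one, via lithiodithiane 15 (not isolated), via lithium enolate 16 (not isolated)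
Conditions: n-BuLi, THF, −78 to −30 °C; 6, −78 °C; DMPU, 14, −78 to −30 °C; aq NH4Cl
Reagents that add atoms: none
Why: n-BuLi removes the C2 proton of 8 to give the sulfur- and aryl-stabilised anion 15, which adds as a soft nucleophile to C4 of butenolide 6 (Michael addition) to give lithium enolate 16, and 16 is then benzylated on carbon at C3 by bromide 14 in an SN2 reaction once DMPU is present. The closest known reaction type is the one-flask conjugate addition of 2-aryl-2-lithio-1,3-dithianes to 5-substituted furan-2(5H)-ones with alkylation of the resulting enolate, so the step applies known chemistry to a new pair of aryl groups. No ring is closed; the two new bonds are C4–C(dithiane) and C3–CH2(ring B). The C4 stereocentre (R) is set by attack on the face of the flat butenolide opposite the C5 silyloxymethyl group. The C3 stereocentre (R) is set by alkylation of the enolate on the face opposite the bulky C4 dithianyl group, which gives the 3,4-trans-4,5-trans lactone. The step needs 1,4-addition in preference to 1,2-addition and to deprotonation at C5, which the delocalised, hindered anion at −78 °C should secure, and it needs a single C-alkylation, which the reactive benzylic bromide and the crowded product should secure.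

Step 10
Reactants: 17 (3R,4R,5R)-3-(2,4-bis(benzyloxy)-3-methoxybenzyl)-4-(2-(4-(benzyloxy)-3-methoxyphenyl)-1,3-dithian-2-yl)-5-((tert-butyldiphenylsilyloxy)methyl)dihydrofuran-2(3H)-one
Product: 18 (3R,4R,5R)-3-(2,4-bis(benzyloxy)-3-methoxybenzyl)-4-(4-(benzyloxy)-3-methoxybenzyl)-5-((tert-butyldiphenylsilyloxy)methyl)dihydrofuran-2(3H)-one
Conditions: NiCl2·6H2O, NaBH4, MeOH/THF, 0 °C to rt
Reagents that add atoms: none
Why: Reductive desulfurisation of the benzylic dithioketal by Ni2B formed in the flask cleaves both C–S bonds to leave the ring A benzylic CH2, under conditions that should spare aryl benzyl ethers, the silyl ether and the lactone and that do not touch C3, C4 or C5.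

Step 11
Reactants: 18 (3R,4R,5R)-3-(2,4-bis(benzyloxy)-3-methoxybenzyl)-4-(4-(benzyloxy)-3-methoxybenzyl)-5-((tert-butyldiphenylsilyloxy)methyl)dihydrofuran-2(3H)-one
Product: 19 (3R,4R,5R)-3-(2,4-bis(benzyloxy)-3-methoxybenzyl)-4-(4-(benzyloxy)-3-methoxybenzyl)-5-(hydroxymethyl)dihydrofuran-2(3H)-one
Conditions: TBAF, AcOH, THF, 0 °C to rt
Reagents that add atoms: none
Why: Fluoride-mediated cleavage of the silyl ether, buffered with acetic acid so that the alkoxide formed neither epimerises C3 nor moves the lactone.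

Step 12
Reactants: 19 (3R,4R,5R)-3-(2,4-bis(benzyloxy)-3-methoxybenzyl)-4-(4-(benzyloxy)-3-methoxybenzyl)-5-(hydroxymethyl)dihydrofuran-2(3H)-one
Product: 23 (3R,4R)-3-(2,4-bis(benzyloxy)-3-methoxybenzyl)-4-(4-(benzyloxy)-3-methoxybenzyl)dihydrofuran-2(3H)-one, via diol carboxylate 20 (not isolated), via aldehyde carboxylate 21 (not isolated), via hydroxy carboxylate 22 (not isolated)
Conditions: 1 M NaOH, THF/MeOH, rt; 1 M HCl to pH 7–8, NaIO4, H2O, 0 °C; NaBH4, 0 °C; 2 M HCl to pH 2, rt (Na2S2O3 wash on work-up)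
Reagents that add atoms: none
Why: Saponification frees the 1,2-diol made of C5 and its exocyclic CH2OH, NaIO4 cleaves it (Malaprade glycol cleavage) so that C5 becomes an aldehyde, NaBH4 reduces the aldehyde at once before the neighbouring C4 can epimerise, and acid closes the 4-hydroxy acid back to the gamma-lactone (lactonisation), which leaves C3 and C4 as set in step 9.

Step 13
Reactants: 23 (3R,4R)-3-(2,4-bis(benzyloxy)-3-methoxybenzyl)-4-(4-(benzyloxy)-3-methoxybenzyl)dihydrofuran-2(3H)-one
Product: 24 (3R,4R)-3-(2,4-dihydroxy-3-methoxybenzyl)-4-(4-hydroxy-3-methoxybenzyl)dihydrofuran-2(3H)-one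
Conditions: H2 (1 atm), 10% Pd/C, EtOAc/EtOH, rt
Reagents that add atoms: none
Why: Hydrogenolysis of the three aryl benzyl ethers over Pd/C under neutral conditions leaves the lactone, the benzylic C–C bonds and both stereocentres unchanged.

**Compound list**

1 | (R)-5-(hydroxymethyl)dihydrofuran-2(3H)-one | O=C1CC[C@H](CO)O1 | starting material
2 | (R)-5-((tert-butyldiphenylsilyloxy)methyl)dihydrofuran-2(3H)-one | O=C1CC[C@H](CO[Si](c2ccccc2)(c2ccccc2)C(C)(C)C)O1 | intermediate
3 | lithium (R)-5-((tert-butyldiphenylsilyloxy)methyl)-4,5-dihydrofuran-2-olate (lithium enolate of 2) | [Li]OC1=CC[C@H](CO[Si](c2ccccc2)(c2ccccc2)C(C)(C)C)O1 | intermediate (not isolated)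
4 | (5R)-5-((tert-butyldiphenylsilyloxy)methyl)-3-(phenylselanyl)dihydrofuran-2(3H)-one, both C3 epimers | O=C1C([Se]c2ccccc2)C[C@H](CO[Si](c3ccccc3)(c3ccccc3)C(C)(C)C)O1 | intermediate
5 | (5R)-5-((tert-butyldiphenylsilyloxy)methyl)-3-(phenylseleninyl)dihydrofuran-2(3H)-one (selenoxide) | O=C1C([Se](=O)c2ccccc2)C[C@H](CO[Si](c3ccccc3)(c3ccccc3)C(C)(C)C)O1 | intermediate (not isolated)
6 | (R)-5-((tert-butyldiphenylsilyloxy)methyl)furan-2(5H)-one | O=C1C=C[C@H](CO[Si](c2ccccc2)(c2ccccc2)C(C)(C)C)O1 | intermediate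
7 | 4-(benzyloxy)-3-methoxybenzaldehyde | COc1cc(C=O)ccc1OCc1ccccc1 | starting material
8 | 2-(4-(benzyloxy)-3-methoxyphenyl)-1,3-dithiane | COc1cc(C2SCCCS2)ccc1OCc1ccccc1 | intermediate
9 | 2-methoxyresorcinol | COc1c(O)cccc1O | starting material
10 | 1,3-bis(benzyloxy)-2-methoxybenzene | COc1c(OCc2ccccc2)cccc1OCc1ccccc1 | intermediate
11 | N-(2,4-bis(benzyloxy)-3-methoxybenzylidene)-N-methylmethanaminium chloride | C[N+](C)=Cc1ccc(OCc2ccccc2)c(OC)c1OCc1ccccc1.[Cl-] | intermediate (not isolated)
12 | 2,4-bis(benzyloxy)-3-methoxybenzaldehyde | COc1c(OCc2ccccc2)ccc(C=O)c1OCc1ccccc1 | intermediate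
13 | (2,4-bis(benzyloxy)-3-methoxyphenyl)methanol | COc1c(OCc2ccccc2)ccc(CO)c1OCc1ccccc1 | intermediate
14 | 2,4-bis(benzyloxy)-3-methoxybenzyl bromide | BrCc1ccc(OCc2ccccc2)c(OC)c1OCc1ccccc1 | intermediate
15 | 2-(4-(benzyloxy)-3-methoxyphenyl)-2-lithio-1,3-dithiane | [Li]C1(c2ccc(OCc3ccccc3)c(OC)c2)SCCCS1 | intermediate (not isolated)
16 | lithium (4R,5R)-4-(2-(4-(benzyloxy)-3-methoxyphenyl)-1,3-dithian-2-yl)-5-((tert-butyldiphenylsilyloxy)methyl)-4,5-dihydrofuran-2-olate | [Li]OC1=C[C@@H](C2(c3ccc(OCc4ccccc4)c(OC)c3)SCCCS2)[C@H](CO[Si](c2ccccc2)(c2ccccc2)C(C)(C)C)O1 | intermediate (not isolated)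
17 | (3R,4R,5R)-3-(2,4-bis(benzyloxy)-3-methoxybenzyl)-4-(2-(4-(benzyloxy)-3-methoxyphenyl)-1,3-dithian-2-yl)-5-((tert-butyldiphenylsilyloxy)methyl)dihydrofuran-2(3H)-one | O=C1O[C@@H](CO[Si](c2ccccc2)(c2ccccc2)C(C)(C)C)[C@H](C2(c3ccc(OCc4ccccc4)c(OC)c3)SCCCS2)[C@H]1Cc1ccc(OCc2ccccc2)c(OC)c1OCc1ccccc1 | intermediate
18 | (3R,4R,5R)-3-(2,4-bis(benzyloxy)-3-methoxybenzyl)-4-(4-(benzyloxy)-3-methoxybenzyl)-5-((tert-butyldiphenylsilyloxy)methyl)dihydrofuran-2(3H)-one | O=C1O[C@@H](CO[Si](c2ccccc2)(c2ccccc2)C(C)(C)C)[C@H](Cc2ccc(OCc3ccccc3)c(OC)c2)[C@H]1Cc1ccc(OCc2ccccc2)c(OC)c1OCc1ccccc1 | intermediate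
19 | (3R,4R,5R)-3-(2,4-bis(benzyloxy)-3-methoxybenzyl)-4-(4-(benzyloxy)-3-methoxybenzyl)-5-(hydroxymethyl)dihydrofuran-2(3H)-one | O=C1O[C@@H](CO)[C@H](Cc2ccc(OCc3ccccc3)c(OC)c2)[C@H]1Cc1ccc(OCc2ccccc2)c(OC)c1OCc1ccccc1 | intermediate
20 | sodium (2R,3R,4R)-2-(2,4-bis(benzyloxy)-3-methoxybenzyl)-3-(4-(benzyloxy)-3-methoxybenzyl)-4,5-dihydroxypentanoate | [Na+].[O-]C(=O)[C@H](Cc1ccc(OCc2ccccc2)c(OC)c1OCc1ccccc1)[C@@H](Cc1ccc(OCc2ccccc2)c(OC)c1)[C@@H](O)CO | intermediate (not isolated)
21 | sodium (2R,3R)-2-(2,4-bis(benzyloxy)-3-methoxybenzyl)-3-(4-(benzyloxy)-3-methoxybenzyl)-4-oxobutanoate | [Na+].[O-]C(=O)[C@H](Cc1ccc(OCc2ccccc2)c(OC)c1OCc1ccccc1)[C@@H](Cc1ccc(OCc2ccccc2)c(OC)c1)C=O | intermediate (not isolated)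
22 | sodium (2R,3R)-2-(2,4-bis(benzyloxy)-3-methoxybenzyl)-3-(4-(benzyloxy)-3-methoxybenzyl)-4-hydroxybutanoate | [Na+].[O-]C(=O)[C@H](Cc1ccc(OCc2ccccc2)c(OC)c1OCc1ccccc1)[C@@H](Cc1ccc(OCc2ccccc2)c(OC)c1)CO | intermediate (not isolated)
23 | (3R,4R)-3-(2,4-bis(benzyloxy)-3-methoxybenzyl)-4-(4-(benzyloxy)-3-methoxybenzyl)dihydrofuran-2(3H)-one | O=C1OC[C@H](Cc2ccc(OCc3ccccc3)c(OC)c2)[C@H]1Cc1ccc(OCc2ccccc2)c(OC)c1OCc1ccccc1 | intermediate
24 | (3R,4R)-3-(2,4-dihydroxy-3-methoxybenzyl)-4-(4-hydroxy-3-methoxybenzyl)dihydrofuran-2(3H)-one | COc1cc(C[C@H]2COC(=O)[C@@H]2Cc2ccc(O)c(OC)c2O)ccc1O | target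

**Step count**

Total: 13 steps. Longest linear sequence: 9 steps (steps 5, 6, 7, 8, 9, 10, 11, 12, 13).

**Steps most likely to fail, with fallbacks**

1. Step 9. The alkylation may fail because the electron-rich bromide 14 decomposes before it reaches the hindered enolate, or because the enolate is quenched by proton transfer. The addition may also be eroded by deprotonation of 6 at C5 or by 1,2-addition.
The fallback sets out from 8 and 6, with 15 and 16 formed as in step 9, and uses the stable aldehyde 12 in place of bromide 14. Enolate 16 is trapped at −78 °C by 12 in an aldol addition anti to the dithianyl group. This should give (3S,4R,5R)-3-((2,4-bis(benzyloxy)-3-methoxyphenyl)(hydroxy)methyl)-4-(2-(4-(benzyloxy)-3-methoxyphenyl)-1,3-dithian-2-yl)-5-((tert-butyldiphenylsilyloxy)methyl)dihydrofuran-2(3H)-one F1 as both carbinol epimers; the C3 descriptor changes only because the ranking of the substituents changes. The hydroxyl group is thioacylated with 1,1'-thiocarbonyldiimidazole in warm THF to give O-((2,4-bis(benzyloxy)-3-methoxyphenyl)((3S,4R,5R)-4-(2-(4-(benzyloxy)-3-methoxyphenyl)-1,3-dithian-2-yl)-5-((tert-butyldiphenylsilyloxy)methyl)-2-oxotetrahydrofuran-3-yl)methyl) 1H-imidazole-1-carbothioate F2. Barton–McCombie deoxygenation (Bu3SnH in slight excess, AIBN, toluene, 80 °C) then removes the benzylic oxygen and the route is rejoined at 17. An acid-mediated ionic reduction of F1 is avoided on purpose, because the benzylic cation would close onto ring A.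

2. Step 12. C4 may epimerise while C5 is an aldehyde, the cleavage may be incomplete, or the lactone may fail to close cleanly.
The fallback sets out from 19 and never passes through an aldehyde next to C4. The primary alcohol is oxidised (TEMPO cat., PhI(OAc)2, MeCN/H2O) to (2R,3R,4R)-4-(2,4-bis(benzyloxy)-3-methoxybenzyl)-3-(4-(benzyloxy)-3-methoxybenzyl)-5-oxotetrahydrofuran-2-carboxylic acid F3. The acid is coupled with N-hydroxypyridine-2-thione (N,N'-dicyclohexylcarbodiimide, CH2Cl2, dark) to give 2-thioxopyridin-1(2H)-yl (2R,3R,4R)-4-(2,4-bis(benzyloxy)-3-methoxybenzyl)-3-(4-(benzyloxy)-3-methoxybenzyl)-5-oxotetrahydrofuran-2-carboxylate F4. Barton reductive decarboxylation (t-BuSH, visible light, THF) replaces the carboxyl group by hydrogen through the oxygen-stabilised C5 radical, and the route is rejoined at 23.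

3. Step 10. Desulfurisation may stop at a ring-opened thioether, NaBH4 may partly reduce the lactone, or benzyl ethers may be lost on the nickel surface.
The fallback sets out from 17 and replaces the nickel surface reaction by a homolytic chain reduction: Bu3SnH (excess), AIBN, toluene, reflux. This cleaves both benzylic C–S bonds through sulfur-stabilised benzylic radicals and should leave benzyl ethers, the silyl ether and the lactone alone. It returns to the route at 18 and makes no compound outside the route (F0).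

**Further compounds**

F1 | step 9 | (3S,4R,5R)-3-((2,4-bis(benzyloxy)-3-methoxyphenyl)(hydroxy)methyl)-4-(2-(4-(benzyloxy)-3-methoxyphenyl)-1,3-dithian-2-yl)-5-((tert-butyldiphenylsilyloxy)methyl)dihydrofuran-2(3H)-one | O=C1O[C@@H](CO[Si](c2ccccc2)(c2ccccc2)C(C)(C)C)[C@H](C2(c3ccc(OCc4ccccc4)c(OC)c3)SCCCS2)[C@H]1C(O)c1ccc(OCc2ccccc2)c(OC)c1OCc1ccccc1
F2 | step 9 | O-((2,4-bis(benzyloxy)-3-methoxyphenyl)((3S,4R,5R)-4-(2-(4-(benzyloxy)-3-methoxyphenyl)-1,3-dithian-2-yl)-5-((tert-butyldiphenylsilyloxy)methyl)-2-oxotetrahydrofuran-3-yl)methyl) 1H-imidazole-1-carbothioate | O=C1O[C@@H](CO[Si](c2ccccc2)(c2ccccc2)C(C)(C)C)[C@H](C2(c3ccc(OCc4ccccc4)c(OC)c3)SCCCS2)[C@H]1C(OC(=S)n1ccnc1)c1ccc(OCc2ccccc2)c(OC)c1OCc1ccccc1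
F3 | step 12 | (2R,3R,4R)-4-(2,4-bis(benzyloxy)-3-methoxybenzyl)-3-(4-(benzyloxy)-3-methoxybenzyl)-5-oxotetrahydrofuran-2-carboxylic acid | O=C1O[C@@H](C(=O)O)[C@H](Cc2ccc(OCc3ccccc3)c(OC)c2)[C@H]1Cc1ccc(OCc2ccccc2)c(OC)c1OCc1ccccc1
F4 | step 12 | 2-thioxopyridin-1(2H)-yl (2R,3R,4R)-4-(2,4-bis(benzyloxy)-3-methoxybenzyl)-3-(4-(benzyloxy)-3-methoxybenzyl)-5-oxotetrahydrofuran-2-carboxylate | O=C1O[C@@H](C(=O)ON2C=CC=CC2=S)[C@H](Cc2ccc(OCc3ccccc3)c(OC)c2)[C@H]1Cc1ccc(OCc2ccccc2)c(OC)c1OCc1ccccc1
F0 | step 10 | none | none
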